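**Assumption:** chloromethyl methyl ether, paraformaldehyde, methyl chloroformate and the bases, catalysts and solvents named are treated as purchased reagents. The target has no stereocentre and no stereogenic double bond, so no SMILES string of the main route carries a stereodescriptor.

## The problem

Broussonol D (24) is a flavonol. Ring A (C4a to C8a) carries hydroxyls at C5 and C7 and a prenyl group at C8, ring C carries the C4 carbonyl and the 3-hydroxyl, and ring B, joined at C2, is a 3',4'-catechol with a second prenyl group at C5'. With nothing to control in space, the difficulty is regiochemistry and functional-group tolerance. On ring A the prenyl group must end at C8 and not at C6; these positions differ only in which of the two ortho oxygens of a phloroglucinol unit becomes O1. On ring B the prenyl group must sit next to the 4'-oxygen. Each prenyl group lies ortho to a phenol, so protic and Lewis acids can close it to a 2,2-dimethylchroman, and its trisubstituted alkene is consumed by peracids, dioxiranes and hydrogenation. This excludes benzyl and methyl ethers as protecting groups and the usual epoxidative routes to the 3-hydroxyl. The five free hydroxyls form an electron-rich system that is air-sensitive in base, so they should be unmasked last and under mild conditions. The feature that opens the key step is that C4 is ortho to the oxygen-bearing C8a: in a ring A salicylaldehyde whose formyl carbon is C4 and whose free phenol is the future O1, a metal held by the phenoxide reaches the formyl C-H through a five-membered metallacycle. The resulting acyl metal can be joined to a one-carbon donor (C3) that already carries the ring B aroyl carbon (C2), after which O1 and C2 are placed to close ring C by loss of water.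

## Retrosynthesis

**24 to 23.** The last bonds cut are the four aryl O-CH2 bonds of acetal protecting groups, which leads to the tetrakis(methoxymethyl) ether 23. Methoxymethyl ethers are preferred to benzyl ethers (hydrogenolysis would saturate the prenyl groups), to methyl ethers (boron halides would cyclise the prenyl groups onto the neighbouring oxygens) and to silyl ethers (too labile toward the basic steps before). The forward reaction must be an acetal exchange mild enough to leave two ortho-prenylphenols intact.

**23 to 20.** Cutting the C3-O bond leads to flavone 20. The neighbouring choices are worse here. Oxidative cyclisation of a chalcone (Algar-Flynn-Oyamada) tends to divert to aurones when the position that becomes C5 is oxygenated. Electrophilic epoxidation of C2-C3 would attack the two prenyl alkenes first. In 20 the C3-H is the most acidic C-H, so the forward step can be deprotonation, boron trapping and nucleophilic peroxide oxidation by way of 21 and 22. Compound 20 is simpler by one oxygen and lacks the oxidation-prone 3-hydroxypyranone.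

**20 to 7 and 18.** Ring C is opened at C4-C3 and O1-C2. This divides 20 into salicylaldehyde 7 (ring A plus C4) and aroyl sulfoxonium ylide 18 (ring B plus C2 and C3), two fragments of similar size. The classical neighbour (O-acylation of an ortho-hydroxyacetophenone, Baker-Venkataraman shift, acid cyclisation) makes C3-C2 instead and needs three operations with strong base and strong acid. The present cut needs one catalytic operation in a buffered medium and uses an aldehyde that is one step from phenol 6. The forward reaction must activate the formyl C-H of 7 selectively, join it to the ylide carbon of 18 to give diketone 19, and dehydrate 19 to 20 in the same flask, without touching two alkenes and four acetals.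

**18 to 16 and 17.** Ylide 18 is cut between the carbonyl carbon and the ylide carbon, giving methyl ester 16 and the methylide derived from 17. An ester is chosen over an acid chloride because making an acid chloride next to four acetal oxygens is risky.

**16 to 14.** The ester carbon is removed next: 16 comes from aryl bromide 14 through aryllithium 15. Bromine serves as a placeholder for the carbon that becomes C2, so ring B oxygenation and prenylation can be done on a cheap salicylaldehyde. The halogen sits para to the phenol and blocks that position during the rearrangement.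

**14 to 13 to 11.** Compound 14 is the bis-acetal of catechol 13. The C3'-O bond of 13 is traced to the formyl group of salicylaldehyde 11, through formate 12. The formyl group has two jobs: it blocks one ortho position during prenyl transfer and then becomes the 3'-oxygen. The alternative, mono-alkylating a preformed catechol at the correct oxygen, would rest on a small difference in acidity.

**11 to 10 to 9 to 8 and 3.** The aryl-CH2 bond of the ring B prenyl group is cut by a [3,3] shift back to the 1,1-dimethylallyl ether 10, which comes from propargyl ether 9 and so from 8 and 3. In 10 one ortho carbon bears the formyl group and the para carbon bears bromine, so the allyl unit can arrive only at the carbon that becomes C5'. Direct C-prenylation of a phenoxide would give O/C and ortho/para mixtures.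

**7 to 6.** On the ring A side the aryl-CHO bond (C4a-C4) of 7 is cut to phenol 6. Compound 6 has one free ortho position, so an ortho-specific formylation can only give 7, the isomer that leads to the 8-prenyl flavone. The remaining ring CH lies para to the phenol and is not addressed.

**6 to 5 to 4 to 2 and 3, and 2 to 1.** The ring A prenyl C-C bond is cut by the same [3,3] logic to ether 5, made from propargyl ether 4 and so from 2 and 3; 2 is the bis-acetal of 1. Because 5 is symmetric, its two ortho carbons are identical and the rearrangement has one possible product. The price is a statistical double protection of 1 at the start.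

## Roads not taken

**Alternative 1:** aryne insertion into an arylpropiolic acid.
- **Cut:** C8a-O1 and C4a-C4.
- **Forward key step:** CsF would release the C4a-C8a aryne from ortho-silyl aryl triflate A2 in the presence of ring B arylpropiolic acid A3. The carboxylate oxygen adds at C8a, the C4a anion attacks the acyl carbon, and the strained intermediate opens to the ortho-hydroxyaryl ynone A1 with no new ring kept. A separate base-mediated 6-endo-dig closure would then give 20.
- **Merits:** the step is metal-free and convergent. The 5-alkoxy group polarises the aryne so that oxygen attacks C8a, the wanted carbon.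
- **Weak points:** A2 needs several steps beyond phenol 6 (ortho silylation and triflation on a fully substituted ring). An aryne next to a prenyl group can react with that alkene or its allylic hydrogens. The prenyl group also hinders attack at C8a. A3 needs alkyne installation and carboxylation from 14. Ring C is not closed in the key step, and the later closure raises the 5-exo (aurone) versus 6-endo question.
- **Comparison:** this road is better in avoiding cationic rhodium and silver, so acetal stability toward a Lewis acid and ylide self-coupling do not arise. Against that, the chosen plan uses aldehyde 7, one step from 6, needs no aryne beside an alkene, and closes ring C in the same flask; it should be shorter by about four steps.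

**Alternative 2:** Danheiser benzannulation of a fully differentiated ring A.
- **Cut:** three ring A bonds, C8a-C8, C7-C6 and C8a-C4a.
- **Forward key step:** heating 3-ethoxycyclobutenone A5 with prenyl-substituted siloxyalkyne A6 would give a vinylketene, a [2+2] adduct, a dienylketene and, after 6π closure, phenol A4. In A4 the free hydroxyl (future O1), the silyl ether (future 7-oxygen) and the ethyl ether (future 5-oxygen) are all different, and the prenyl group is fixed between the first two.
- **Merits:** complete regiocontrol and three orthogonal oxygens in one step.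
- **Weak points:** the differentiation is more than the target asks, since both the 5- and 7-oxygens end as free phenols and the symmetry of 5 already fixes the prenyl position. A5 and A6 each need several steps. The ethyl ether must be cleaved at the end by a Lewis acid, next to ortho-prenylphenols. A4 still lacks C4, so formylation and all of ring C remain; the road replaces only steps 1 to 4.
- **Comparison:** this road would be better if the 5- and 7-hydroxyls had to be told apart, for example for selectively O-alkylated analogues. For 24 the chosen plan reaches 6 in four steps from commodity chemicals and ends in acetals, not an ethyl ether.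

**Alternative 3:** twin sigmatropic delivery of both prenyl groups.
- **Cut:** the two aryl-CH2 bonds at C8 and C5', on a complete flavonol core derived from quercetin A9.
- **Forward key step:** heating the 5-O-prenyl 4'-O-(1,1-dimethylallyl) ether A8 with Eu(fod)3 would move the 5-O-prenyl group by a Claisen shift to C6 and a Cope shift to C8, and the 4'-O-allyl group by a single [3,3] shift to C5'. This gives A7, which needs only acetal removal.
- **Merits:** potentially the shortest road. The 3-hydroxyl is present from the start, both prenyl groups arrive in one step, and no C-H activation or C3 oxidation is needed.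
- **Weak points:** A8 requires telling apart the five hydroxyls of A9, in particular 3' from 4', with a tertiary allyl ether on one and a primary prenyl ether on the chelated, least reactive 5-hydroxyl. The C6 dienone can tautomerise (C6 bears hydrogen) to a 6-(1,1-dimethylallyl) product or lead to 6-prenyl material, so C8/C6 mixtures are likely. Two different rearrangements must run cleanly under one set of conditions, with a Lewis acid present beside newly freed ortho-prenylphenols.
- **Comparison:** this road is better in step count and in avoiding both the rhodium step and the C3 oxidation. The chosen plan sets against it regiochemical certainty at C8 and C5' (each prenyl is delivered to the only open ortho carbon) and no selective protection of a pentahydroxyflavonol.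

Key step: step 13

## Route

Step 1
Reactants: 1 phloroglucinol
Product: 2 3,5-bis(methoxymethoxy)phenol
Conditions: MOMCl (2.0 equiv), i-Pr2NEt (2.2 equiv), DMF, 0 °C to rt; chromatography
Reagents that add atoms: chloromethyl methyl ether, COCCl
Why: Williamson-type O-alkylation giving the acetals; the three hydroxyls of 1 are equivalent, so only the degree of alkylation must be set by stoichiometry, and the mono- and tris-ethers are separated by chromatography.

Step 2
Reactants: 2 3,5-bis(methoxymethoxy)phenol; 3 3-chloro-3-methylbut-1-yne
Product: 4 1,3-bis(methoxymethoxy)-5-[(2-methylbut-3-yn-2-yl)oxy]benzene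
Conditions: CuCl2·2H2O (1 mol %), DBU, MeCN, 0 °C
Reagents that add atoms: none
Why: Copper-catalysed propargylic etherification of a phenol with a tertiary propargylic chloride (attack of phenoxide at the tertiary carbon of a copper-bound propargyl/allenylidene species); the acetals are stable to the amidine base.

Step 3
Reactants: 4 1,3-bis(methoxymethoxy)-5-[(2-methylbut-3-yn-2-yl)oxy]benzene
Product: 5 1,3-bis(methoxymethoxy)-5-[(2-methylbut-3-en-2-yl)oxy]benzene
Conditions: H2 (1 atm), Pd/CaCO3 poisoned with Pb(OAc)2 (Lindlar catalyst), quinoline, EtOAc, rt
Reagents that add atoms: none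
Why: Lindlar semihydrogenation of the terminal alkyne stops at the alkene; it is needed because the propargyl ether itself would rearrange to a 2,2-dimethylchromene on heating.

Step 4
Reactants: 5 1,3-bis(methoxymethoxy)-5-[(2-methylbut-3-en-2-yl)oxy]benzene
Product: 6 3,5-bis(methoxymethoxy)-2-(3-methylbut-2-en-1-yl)phenol
Conditions: toluene, 110 °C
Reagents that add atoms: none
Why: Aromatic Claisen rearrangement; the [3,3] shift turns the 1,1-dimethylallyl ether into a prenyl group at an ortho carbon, the two ortho carbons are equivalent by symmetry, and the ortho dienone bears hydrogen and tautomerises before a Cope shift to the para carbon can compete.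

Step 5
Reactants: 6 3,5-bis(methoxymethoxy)-2-(3-methylbut-2-en-1-yl)phenol
Product: 7 2-hydroxy-4,6-bis(methoxymethoxy)-3-(3-methylbut-2-en-1-yl)benzaldehyde
Conditions: MgCl2 (2 equiv), Et3N (4 equiv), (CH2O)n (6 equiv), MeCN, reflux
Reagents that add atoms: formaldehyde (used as paraformaldehyde), C=O
Why: Casnati-Skattebøl ortho-formylation: the magnesium phenoxide delivers formaldehyde only to an ortho carbon and 6 has a single free one, so the aldehyde must land between the phenol and an acetal; a second formaldehyde oxidises the benzylic alkoxide by hydride transfer, and the amine-buffered medium should spare the acetals and the prenyl group.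

Step 6
Reactants: 8 5-bromosalicylaldehyde; 3 3-chloro-3-methylbut-1-yne
Product: 9 5-bromo-2-[(2-methylbut-3-yn-2-yl)oxy]benzaldehyde
Conditions: CuCl2·2H2O (1 mol %), DBU, MeCN, 0 °C
Reagents that add atoms: none
Why: The same copper-catalysed propargylic etherification as in step 2; the acidic chelated phenol of 8 is readily deprotonated, and the aldehyde and aryl bromide are inert.

Step 7
Reactants: 9 5-bromo-2-[(2-methylbut-3-yn-2-yl)oxy]benzaldehyde
Product: 10 5-bromo-2-[(2-methylbut-3-en-2-yl)oxy]benzaldehyde
Conditions: H2 (1 atm), Pd/CaCO3 poisoned with Pb(OAc)2 (Lindlar catalyst), quinoline, EtOAc, rt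
Reagents that add atoms: none
Why: Lindlar semihydrogenation; the poisoned catalyst at atmospheric pressure should reduce neither the aryl bromide nor the aldehyde.

Step 8
Reactants: 10 5-bromo-2-[(2-methylbut-3-en-2-yl)oxy]benzaldehyde
Product: 11 5-bromo-2-hydroxy-3-(3-methylbut-2-en-1-yl)benzaldehyde
Conditions: xylenes, 140 °C
Reagents that add atoms: none
Why: Aromatic Claisen rearrangement; one ortho carbon bears the formyl group and the para carbon bears bromine, so only C3 can accept the allyl unit and rearomatise, placing the prenyl group next to the phenol.

Step 9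
Reactants: 11 5-bromo-2-hydroxy-3-(3-methylbut-2-en-1-yl)benzaldehyde
Product: 13 5-bromo-3-(3-methylbut-2-en-1-yl)benzene-1,2-diol, via aryl formate 12 (not isolated)
Conditions: 30% H2O2, NaOH (aq), THF, 0 °C to rt, N2; then dilute HCl to pH 4
Reagents that add atoms: hydrogen peroxide, OO
Why: Dakin oxidation: hydroperoxide adds to the aldehyde, the aryl group migrates to oxygen with help from the ortho phenoxide, and formate 12 is saponified in the same pot; nucleophilic alkaline peroxide does not epoxidise the isolated alkene, and the catechol is acidified and used at once to limit air oxidation.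

Step 10
Reactants: 13 5-bromo-3-(3-methylbut-2-en-1-yl)benzene-1,2-diol
Product: 14 5-bromo-1,2-bis(methoxymethoxy)-3-(3-methylbut-2-en-1-yl)benzene
Conditions: MOMCl (3 equiv), i-Pr2NEt (4 equiv), CH2Cl2, 0 °C to rt
Reagents that add atoms: chloromethyl methyl ether, COCCl
Why: Williamson-type double O-alkylation of the catechol under amine base, which also keeps the ortho-prenylphenol away from acid.

Step 11
Reactants: 14 5-bromo-1,2-bis(methoxymethoxy)-3-(3-methylbut-2-en-1-yl)benzene
Product: 16 methyl 3,4-bis(methoxymethoxy)-5-(3-methylbut-2-en-1-yl)benzoate, via aryllithium 15 (not isolated)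
Conditions: n-BuLi (1.05 equiv), THF, -78 °C; then cannulated into ClCO2Me (3 equiv), THF, -78 °C
Reagents that add atoms: methyl chloroformate, COC(=O)Cl
Why: Bromine-lithium exchange at -78 °C is faster than ortho-lithiation beside the acetals; inverse addition of the aryllithium to excess chloroformate gives the ester and limits diaryl ketone formation.

Step 12
Reactants: 16 methyl 3,4-bis(methoxymethoxy)-5-(3-methylbut-2-en-1-yl)benzoate; 17 trimethylsulfoxonium iodide
Product: 18 1-[3,4-bis(methoxymethoxy)-5-(3-methylbut-2-en-1-yl)phenyl]-2-[dimethyl(oxo)-λ6-sulfanylidene]ethan-1-one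
Conditions: Me3S(O)I (3 equiv), KOt-Bu (3 equiv), THF, reflux; then 16, reflux
Reagents that add atoms: none
Why: Acylation of dimethylsulfoxonium methylide (the Corey-Chaykovsky reagent) by an ester; the β-keto ylide formed is stabilised and does not react further, and acetals and alkene are inert to the base.

Step 13
Reactants: 7 2-hydroxy-4,6-bis(methoxymethoxy)-3-(3-methylbut-2-en-1-yl)benzaldehyde; 18 1-[3,4-bis(methoxymethoxy)-5-(3-methylbut-2-en-1-yl)phenyl]-2-[dimethyl(oxo)-λ6-sulfanylidene]ethan-1-one
Product: 20 5,7-bis(methoxymethoxy)-2-[3,4-bis(methoxymethoxy)-5-(3-methylbut-2-en-1-yl)phenyl]-8-(3-methylbut-2-en-1-yl)-4H-chromen-4-one, via 1,3-diketone 19 (not isolated)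
Conditions: [Cp*RhCl2]2 (4 mol %), AgSbF6 (16 mol %), NaOAc (0.5 equiv), AcOH (1 equiv), ClCH2CH2Cl, 80 °C, argon; 18 added over 2 h to 7 (1.3 equiv)
Reagents that add atoms: none
Why: AgSbF6 strips chloride from [Cp*RhCl2]2 to give a cationic Cp*Rh fragment of trivalent rhodium, which binds the phenoxide of 7 and cleaves the adjacent formyl C-H to a five-membered acyl rhodacycle (Rh, O1, C8a, C4a, C4). Ylide 18 binds through carbon and loses dimethyl sulfoxide to give a rhodium carbene; migratory insertion of the acyl group forms C4-C3, and protonation by acetic acid releases the ortho-hydroxy 1,3-diketone 19 and returns the catalyst. Diketone 19 closes ring C by 6-exo-trig attack of the phenol oxygen on the aroyl carbonyl (O1-C2) and loses water to give the pyranone of 20. The closest known reaction type is the rhodium-catalysed annulation of salicylaldehydes with sulfoxonium ylides or diazo ketones to chromones, applied here to a more substituted pair. No stereocentre is formed. The selectivity needed is for the formyl C-H over aryl C-H bonds and the two alkenes: the phenoxide chelate places the metal at the formyl hydrogen, the other ortho position of the directing phenol carries the prenyl group, and trisubstituted alkenes insert poorly into a Cp*Rh-acyl bond. Ketone-directed C-H activation of ring B in 18 (C2' and C6' are free) is held down by adding 18 slowly to an excess of 7, and the acetate buffer keeps the medium too weakly acidic to cleave the acetals.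

Step 14
Reactants: 20 5,7-bis(methoxymethoxy)-2-[3,4-bis(methoxymethoxy)-5-(3-methylbut-2-en-1-yl)phenyl]-8-(3-methylbut-2-en-1-yl)-4H-chromen-4-one
Product: 23 3-hydroxy-5,7-bis(methoxymethoxy)-2-[3,4-bis(methoxymethoxy)-5-(3-methylbut-2-en-1-yl)phenyl]-8-(3-methylbut-2-en-1-yl)-4H-chromen-4-one, via 3-lithioflavone 21 (not isolated), via flavone-3-boronate 22 (not isolated)
Conditions: LiN(i-Pr)2 (1.3 equiv), THF, -78 °C; B(OMe)3 (2 equiv), -78 to 0 °C; then 30% H2O2, NaHCO3 (aq), 0 °C
Reagents that add atoms: hydrogen peroxide, OO
Why: Carbonyl-directed lithiation of the flavone C3-H (the most acidic C-H) at -78 °C, borate trapping and boronate oxidation with 1,2-shift of carbon from boron to oxygen; the nucleophilic peroxide spares the prenyl alkenes and the acetals are stable to base.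

Step 15
Reactants: 23 3-hydroxy-5,7-bis(methoxymethoxy)-2-[3,4-bis(methoxymethoxy)-5-(3-methylbut-2-en-1-yl)phenyl]-8-(3-methylbut-2-en-1-yl)-4H-chromen-4-one
Product: 24 Broussonol D, 2-[3,4-dihydroxy-5-(3-methylbut-2-en-1-yl)phenyl]-3,5,7-trihydroxy-8-(3-methylbut-2-en-1-yl)-4H-chromen-4-one
Conditions: HCl (about 1 M) in MeOH, rt to 40 °C, argon, stopped as soon as the last acetal is gone
Reagents that add atoms: none
Why: Acid-catalysed acetal exchange with methanol (transacetalisation to dimethoxymethane); aryl methoxymethyl ethers should cleave at an acidity and temperature below those that protonate the trisubstituted alkenes, the chelated 5-O-acetal going first.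

## Compound list

1 | phloroglucinol | Oc1cc(O)cc(O)c1 | starting material
2 | 3,5-bis(methoxymethoxy)phenol | COCOc1cc(O)cc(OCOC)c1 | intermediate
3 | 3-chloro-3-methylbut-1-yne | C#CC(C)(C)Cl | starting material
4 | 1,3-bis(methoxymethoxy)-5-[(2-methylbut-3-yn-2-yl)oxy]benzene | COCOc1cc(OCOC)cc(OC(C)(C)C#C)c1 | intermediate
5 | 1,3-bis(methoxymethoxy)-5-[(2-methylbut-3-en-2-yl)oxy]benzene | COCOc1cc(OCOC)cc(OC(C)(C)C=C)c1 | intermediate
6 | 3,5-bis(methoxymethoxy)-2-(3-methylbut-2-en-1-yl)phenol | COCOc1cc(O)c(CC=C(C)C)c(OCOC)c1 | intermediate
7 | 2-hydroxy-4,6-bis(methoxymethoxy)-3-(3-methylbut-2-en-1-yl)benzaldehyde | COCOc1cc(OCOC)c(CC=C(C)C)c(O)c1C=O | intermediate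
8 | 5-bromosalicylaldehyde | O=Cc1cc(Br)ccc1O | starting material
9 | 5-bromo-2-[(2-methylbut-3-yn-2-yl)oxy]benzaldehyde | C#CC(C)(C)Oc1ccc(Br)cc1C=O | intermediate
10 | 5-bromo-2-[(2-methylbut-3-en-2-yl)oxy]benzaldehyde | C=CC(C)(C)Oc1ccc(Br)cc1C=O | intermediate
11 | 5-bromo-2-hydroxy-3-(3-methylbut-2-en-1-yl)benzaldehyde | CC(C)=CCc1cc(Br)cc(C=O)c1O | intermediate
12 | 5-bromo-2-hydroxy-3-(3-methylbut-2-en-1-yl)phenyl formate | CC(C)=CCc1cc(Br)cc(OC=O)c1O | intermediate (not isolated)
13 | 5-bromo-3-(3-methylbut-2-en-1-yl)benzene-1,2-diol | CC(C)=CCc1cc(Br)cc(O)c1O | intermediate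
14 | 5-bromo-1,2-bis(methoxymethoxy)-3-(3-methylbut-2-en-1-yl)benzene | CC(C)=CCc1cc(Br)cc(OCOC)c1OCOC | intermediate
15 | [3,4-bis(methoxymethoxy)-5-(3-methylbut-2-en-1-yl)phenyl]lithium | CC(C)=CCc1cc([Li])cc(OCOC)c1OCOC | intermediate (not isolated)
16 | methyl 3,4-bis(methoxymethoxy)-5-(3-methylbut-2-en-1-yl)benzoate | CC(C)=CCc1cc(C(=O)OC)cc(OCOC)c1OCOC | intermediate
17 | trimethylsulfoxonium iodide | C[S+](C)(C)=O.[I-] | starting material
18 | 1-[3,4-bis(methoxymethoxy)-5-(3-methylbut-2-en-1-yl)phenyl]-2-[dimethyl(oxo)-λ6-sulfanylidene]ethan-1-one | CC(C)=CCc1cc(C(=O)C=S(C)(C)=O)cc(OCOC)c1OCOC | intermediate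
19 | 1-[3,4-bis(methoxymethoxy)-5-(3-methylbut-2-en-1-yl)phenyl]-3-[2-hydroxy-4,6-bis(methoxymethoxy)-3-(3-methylbut-2-en-1-yl)phenyl]propane-1,3-dione | CC(C)=CCc1cc(C(=O)CC(=O)c2c(OCOC)cc(OCOC)c(CC=C(C)C)c2O)cc(OCOC)c1OCOC | intermediate (not isolated)
20 | 5,7-bis(methoxymethoxy)-2-[3,4-bis(methoxymethoxy)-5-(3-methylbut-2-en-1-yl)phenyl]-8-(3-methylbut-2-en-1-yl)-4H-chromen-4-one | CC(C)=CCc1cc(-c2cc(=O)c3c(OCOC)cc(OCOC)c(CC=C(C)C)c3o2)cc(OCOC)c1OCOC | intermediate
21 | 3-lithio derivative of 20 | CC(C)=CCc1cc(-c2oc3c(CC=C(C)C)c(OCOC)cc(OCOC)c3c(=O)c2[Li])cc(OCOC)c1OCOC | intermediate (not isolated)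
22 | dimethyl boronate at C3 of 20 | CC(C)=CCc1cc(-c2oc3c(CC=C(C)C)c(OCOC)cc(OCOC)c3c(=O)c2B(OC)OC)cc(OCOC)c1OCOC | intermediate (not isolated)
23 | 3-hydroxy-5,7-bis(methoxymethoxy)-2-[3,4-bis(methoxymethoxy)-5-(3-methylbut-2-en-1-yl)phenyl]-8-(3-methylbut-2-en-1-yl)-4H-chromen-4-one | CC(C)=CCc1cc(-c2oc3c(CC=C(C)C)c(OCOC)cc(OCOC)c3c(=O)c2O)cc(OCOC)c1OCOC | intermediate
24 | Broussonol D | CC(C)=CCc1cc(-c2oc3c(CC=C(C)C)c(O)cc(O)c3c(=O)c2O)cc(O)c1O | target

## Step count and least certain steps

Total step count: 15. Longest linear sequence: 10 steps (steps 6 to 12 from 8, then steps 13 to 15). The ring A branch (steps 1 to 5) has 5 steps.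

**Step 13 (key step).** Three things are most likely to go wrong.
- Self-coupling of ylide 18 by ketone-directed C-H activation of its own ring B may outrun the cross-reaction, because the phenol and formyl group of 7 are both flanked by substituents.
- The 5-O-acetal may be lost by Lewis-acid-assisted cleavage once it lies peri to the new carbonyl.
- The reaction may stall at diketone 19 if the buffered medium is too weakly acidic for dehydration.

Fallback, setting out from 7 and 16 and returning at 20: methylmagnesium bromide is added to aldehyde 7 to give racemic 1-[2-hydroxy-4,6-bis(methoxymethoxy)-3-(3-methylbut-2-en-1-yl)phenyl]ethan-1-ol F1. MnO2 oxidises F1 to 1-[2-hydroxy-4,6-bis(methoxymethoxy)-3-(3-methylbut-2-en-1-yl)phenyl]ethan-1-one F2. The lithium dienolate of F2 (LiN(SiMe3)2, THF, -78 °C to rt) is acylated by ester 16 in a Claisen condensation to give diketone 19. Compound 19 is cyclodehydrated with NaOAc in AcOH at 90 °C to flavone 20. This replaces the C-H annulation by enolate acylation at the cost of three operations.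

**Step 14.** The likely failures are competing ortho-lithiation at C6 between the two acetal oxygens, addition of the amide to C2 with opening of the pyranone, and incomplete borate trapping of the hindered 3-lithio species.

Fallback, setting out from diketone 19 and returning at 24: 19 is isolated by running step 13 without acetic acid at lower temperature, or made by the Claisen condensation above. Its sodium enolate (NaH, THF, 0 °C) is benzoyloxylated at the central carbon with dibenzoyl peroxide to give racemic 2-benzoyloxy-1-[3,4-bis(methoxymethoxy)-5-(3-methylbut-2-en-1-yl)phenyl]-3-[2-hydroxy-4,6-bis(methoxymethoxy)-3-(3-methylbut-2-en-1-yl)phenyl]propane-1,3-dione F3. Methanolic HCl then closes ring C and removes the four acetals in one operation, giving 3-O-benzoyl Broussonol D F4. K2CO3 in degassed MeOH under argon removes the benzoate to give 24. The 3-oxygen thus enters by enolate oxidation and no flavone lithiation is needed.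

**Step 15.** The likely failure is acid-induced cyclisation of a prenyl group onto the freed 7- or 4'-hydroxyl (chroman formation) before the last acetal is cleaved, since the acetals are removed one after another at different rates.

Fallback, setting out from 23 and returning at 24: Me3SiOTf and 2,2'-bipyridyl in CH2Cl2 at 0 °C exchange the aryl methoxymethyl ethers for trimethylsilyl ethers under non-protic conditions. This gives 3,5,7,3',4'-pentakis-O-(trimethylsilyl) Broussonol D F5, drawn with the 3-hydroxyl also silylated. Stirring F5 in aqueous MeOH at rt releases 24 without strong acid.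

**Step 5.** The likely failures are magnesium-chelation-assisted loss of the acetal next to the new aldehyde, and sluggish reaction of the crowded phenoxide that leaves time for diarylmethane formation with formaldehyde.

Fallback, setting out from 1 and returning at 7: the aldehyde is introduced before any protecting group.
- Vilsmeier-Haack formylation of 1 (POCl3, DMF, then water) gives 2,4,6-trihydroxybenzaldehyde F6.
- Two equivalents of MOMCl with i-Pr2NEt leave the chelated hydroxyl free and give 2-hydroxy-4,6-bis(methoxymethoxy)benzaldehyde F7.
- Copper-catalysed etherification with 3 (CuCl2·2H2O, DBU, MeCN) gives 2,4-bis(methoxymethoxy)-6-[(2-methylbut-3-yn-2-yl)oxy]benzaldehyde F8.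
- Lindlar semihydrogenation gives 2,4-bis(methoxymethoxy)-6-[(2-methylbut-3-en-2-yl)oxy]benzaldehyde F9.
- Heating F9 in toluene moves the allyl unit to the one free ortho carbon (Claisen rearrangement) and gives 7.

## Further compounds

F1 | step 13 | 1-[2-hydroxy-4,6-bis(methoxymethoxy)-3-(3-methylbut-2-en-1-yl)phenyl]ethan-1-ol (racemic) | COCOc1cc(OCOC)c(CC=C(C)C)c(O)c1C(C)O
F2 | step 13 | 1-[2-hydroxy-4,6-bis(methoxymethoxy)-3-(3-methylbut-2-en-1-yl)phenyl]ethan-1-one | COCOc1cc(OCOC)c(CC=C(C)C)c(O)c1C(C)=O
F3 | step 14 | 2-benzoyloxy-1-[3,4-bis(methoxymethoxy)-5-(3-methylbut-2-en-1-yl)phenyl]-3-[2-hydroxy-4,6-bis(methoxymethoxy)-3-(3-methylbut-2-en-1-yl)phenyl]propane-1,3-dione (racemic) | CC(C)=CCc1cc(C(=O)C(OC(=O)c2ccccc2)C(=O)c2c(OCOC)cc(OCOC)c(CC=C(C)C)c2O)cc(OCOC)c1OCOC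
F4 | step 14 | 3-O-benzoyl Broussonol D | CC(C)=CCc1cc(-c2oc3c(CC=C(C)C)c(O)cc(O)c3c(=O)c2OC(=O)c2ccccc2)cc(O)c1O
F5 | step 15 | 3,5,7,3',4'-pentakis-O-(trimethylsilyl) Broussonol D | CC(C)=CCc1cc(-c2oc3c(CC=C(C)C)c(O[Si](C)(C)C)cc(O[Si](C)(C)C)c3c(=O)c2O[Si](C)(C)C)cc(O[Si](C)(C)C)c1O[Si](C)(C)C
F6 | step 5 | 2,4,6-trihydroxybenzaldehyde | O=Cc1c(O)cc(O)cc1O
F7 | step 5 | 2-hydroxy-4,6-bis(methoxymethoxy)benzaldehyde | COCOc1cc(O)c(C=O)c(OCOC)c1
F8 | step 5 | 2,4-bis(methoxymethoxy)-6-[(2-methylbut-3-yn-2-yl)oxy]benzaldehyde | COCOc1cc(OCOC)c(C=O)c(OC(C)(C)C#C)c1
F9 | step 5 | 2,4-bis(methoxymethoxy)-6-[(2-methylbut-3-en-2-yl)oxy]benzaldehyde | COCOc1cc(OCOC)c(C=O)c(OC(C)(C)C=C)c1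
A1 | alternative 1 | 3-[3,4-bis(methoxymethoxy)-5-(3-methylbut-2-en-1-yl)phenyl]-1-[2-hydroxy-4,6-bis(methoxymethoxy)-3-(3-methylbut-2-en-1-yl)phenyl]prop-2-yn-1-one | CC(C)=CCc1cc(C#CC(=O)c2c(OCOC)cc(OCOC)c(CC=C(C)C)c2O)cc(OCOC)c1OCOC
A2 | alternative 1 | 3,5-bis(methoxymethoxy)-2-(3-methylbut-2-en-1-yl)-6-(trimethylsilyl)phenyl trifluoromethanesulfonate | COCOc1cc(OCOC)c([Si](C)(C)C)c(OS(=O)(=O)C(F)(F)F)c1CC=C(C)C
A3 | alternative 1 | 3-[3,4-bis(methoxymethoxy)-5-(3-methylbut-2-en-1-yl)phenyl]prop-2-ynoic acid | CC(C)=CCc1cc(C#CC(=O)O)cc(OCOC)c1OCOC
A4 | alternative 2 | 5-ethoxy-2-(3-methylbut-2-en-1-yl)-3-(triisopropylsiloxy)phenol | CCOc1cc(O)c(CC=C(C)C)c(O[Si](C(C)C)(C(C)C)C(C)C)c1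
A5 | alternative 2 | 3-ethoxycyclobut-2-en-1-one | CCOC1=CC(=O)C1
A6 | alternative 2 | triisopropyl[(5-methylhex-4-en-1-yn-1-yl)oxy]silane | CC(C)=CCC#CO[Si](C(C)C)(C(C)C)C(C)C
A7 | alternative 3 | 3,7,3'-tri-O-(methoxymethyl) Broussonol D | CC(C)=CCc1cc(-c2oc3c(CC=C(C)C)c(OCOC)cc(O)c3c(=O)c2OCOC)cc(OCOC)c1O
A8 | alternative 3 | 3,7-bis(methoxymethoxy)-2-{3-(methoxymethoxy)-4-[(2-methylbut-3-en-2-yl)oxy]phenyl}-5-[(3-methylbut-2-en-1-yl)oxy]-4H-chromen-4-one | C=CC(C)(C)Oc1ccc(-c2oc3cc(OCOC)cc(OCC=C(C)C)c3c(=O)c2OCOC)cc1OCOC
A9 | alternative 3 | quercetin | O=c1c(O)c(-c2ccc(O)c(O)c2)oc2cc(O)cc(O)c12
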